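**Assumption (remark on the chemistry):** positions on the dioxin tricycle are numbered as in the name of 9 and this numbering is kept through 23; chloride is assumed to add to methoxy-1,4-benzoquinone at C5, the site taken in Thiele–Winter acetoxylation, and to the chloroquinone 3 at C3, since C6 is the electron-rich enol ether carbon and addition at C2 or C5 cannot end in aromatisation.

## Structural features

Phlorofucofuroeckol A is an achiral, fully aromatic nonaphenol built from five benzene rings, lettered E, A, B, C, D in the order in which they appear in the SMILES. Rings A and B are fused through a 1,4-dioxin (two C–O–C bridges) and rings B and C through a furan (one biaryl C–C bond and one C–O–C bridge), while rings E and D hang as 3,5-dihydroxyphenyl ethers on ring A and ring C. There is no stereocentre, so every problem is regiochemical: ring A carries five oxygens in five different environments, ring B has a single hydrogen, and both the dioxin and the furan can be joined in two orientations. The free polyphenol is fragile (air oxidation, acid-promoted scission of phloroglucinol-type aryl ethers), so all phenols stay as ethers until the last step. The real difficulty lies in the crowded C–O bonds (the ring E ether flanked by two oxygens, the two dioxin bonds) and in telling apart the two para oxygens of ring A. On ring A the carbon bearing the ring E ether and the hydroxylated carbon para to it flank the two dioxin carbons, which makes ring A a reduced 2,3-disubstituted 1,4-benzoquinone. The key step exploits this by bringing ring A in as a 2,3-dichloroquinone whose vinylic chlorides are displaced by the two catechol oxygens of ring B.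

## Logic of the disconnections

**25 to 24.** The nine O–alkyl bonds are cut last, so that the air-sensitive polyphenol appears only once. 24 carries eight methyl ethers and one isopropyl ether, all removable by one Lewis acid. The forward step must cleave alkyl–oxygen bonds and leave the diaryl ether, dioxin and furan bonds alone.

**24 to 23.** The furan C–O bond from the ring B oxygen on C7 to ring C is cut, leaving a 2-arylphenol. A ring C with oxygen on both carbons flanking the biaryl bond could close through either oxygen and give two furans. In 23 one flanking carbon bears hydrogen (next to the ring D ether) and the other a methoxyl, so only one closure exists. The forward step must be a phenol-directed C–H oxidation that tolerates an electron-rich polyether.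

**23 to 16 and 22.** The biaryl bond is cut, which makes the route convergent and divides the molecule into an A–B–E half and a C–D half. Because ring C still has hydrogen at the future furan carbon, the biaryl has three ortho substituents and not four, and 22 has only one ortho substituent next to boron. The forward step needs a halogen on C6 of 16 and a cross-coupling that accepts a free ortho phenol.

**16 to 15 to 13.** The C–Br bond is cut, then the C7 oxygen is traced back to the formyl group of 13. The aldehyde does two jobs: it differentiates the two catechol oxygens in the key step and later becomes the furan oxygen. The forward steps need bromination at C6 (not at C8, and not on rings A or E) and an oxidation in which the ring B aryl group migrates.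

**13 to 11 and 12, then 11 to 10 to 9.** The ring E–oxygen bond is cut at the hindered oxygen of ring A, then the isopropyl ether, then the redox level is changed. Reduction of 9 gives two hydroxyls that differ: the one on C4 has a ring hydrogen as neighbour, the one on C1 lies between a methoxyl and a dioxin oxygen. The forward steps must alkylate the first and arylate the second.

**9 to 5 and 6 (key).** Both dioxin C–O bonds are cut. Ring A is returned to the quinone 5, whose two carbonyls are the para oxygen pair and whose two chlorinated carbons are innately electrophilic, and ring B to the purchasable catechol 6. This removes one ring and two hindered C–O bonds at once and supplies ring A at the right oxidation level. The forward step must set one orientation of two unsymmetrical partners.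

**5 to 4 to 3 to 2 to 1.** The two C–Cl bonds are cut one at a time, each as a hydrochlorination of a quinone followed by reoxidation. Electrophilic chlorine would be drawn to the methoxy-substituted double bond of 1 or, on 2, to the carbon ortho to the methoxyl, which is the wrong side of the ring. Nucleophilic chloride at the quinone level places both chlorines on the side remote from the methoxyl. The forward steps need conjugate addition at the intended carbon twice and a mild oxidant that leaves vinylic chloride and methoxyl alone.

**22 to 21, 21 to 19 and 20, 19 to 17.** The C–B bond, the ring D ether bond and the phenol oxygen (from a formyl group) are cut in turn. The bromine is already in place in purchasable 17, so ring C never has to be halogenated in the presence of the more nucleophilic ring D. The etherification must therefore spare an aryl bromide.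

## Other disconnections considered

**Alternative 1:** The cut removes four of the six carbons of each terminal ring. Rings D and E are traced to the bis(ethynyl ether) A2 of the finished A–B–C core and two molecules of 3-ethoxycyclobut-2-en-1-one A3. In the forward step each molecule of A3 would open thermally to a vinylketene and add [2+2] to one ynol ether unit of A2, ketene carbon to the alkyne CH and α-carbon to the oxygen-bearing carbon. The resulting vinylcyclobutenone would reopen and close by 6π electrocyclisation (Danheiser benzannulation) to give A1.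
- In its favour: the 1,3,5-oxygen pattern of both rings is fixed by the mechanism, and both crowded diaryl ether oxygens are in place before the rings exist. No copper-mediated arylation of a doubly ortho-substituted phenol is needed. On this point it is better than steps 8 and 12 of the chosen plan, and its regiochemical reliability is at least equal to that of a cross-coupling.
- Against it: it constructs two rings that can be bought as 12 and 20. It says nothing about the orientation of the dioxin and the furan, so A2 would still have to come from chemistry like steps 1–7 and 9–15. Two core phenols would have to be turned into sensitive aryl ethynyl ethers with strong base on a substrate with several acidic ring hydrogens, and A3 is itself a reagent that has to be prepared.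
- Comparison: A1 still needs a global dealkylation (equal to step 16) and the plan would be several steps longer.

**Alternative 2:** The cut is in ring A itself: four carbons come from the mixed aryl isopropyl squarate A6 and two from an α-ethoxyvinyl organometallic. Addition to the carbonyl of A6 that is conjugated with the aryloxy group, followed by silylation, would give the racemic cyclobutenone A5. Thermolysis of A5 would open it to a vinylketene whose ketene carbon bonds to the vinyl CH2, and tautomerisation would give the phenol A4 (Moore-type ring expansion).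
- In its favour: ring A is born with ring E attached and with all five oxygens differentiated. The selective alkylation and the hindered arylation (steps 7 and 8) disappear, and here it is the better plan. The electrocyclic cascade is mechanistically as secure as the quinone substitution.
- Against it: the dioxin must then be closed between A4 and ring B by two C–O bond formations in which neither partner is innately electrophilic, and the orientation question returns without the electronic bias of 5. The aryloxy group of A6 can be lost as aryloxide to organometallic reagents. Three protecting-group types have to be handled.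
- Comparison: step count to a ring A building block is about equal (four steps to 5 against about four to A4). The subsequent annulation is where the chosen plan is stronger.

**Alternative 3:** The cut takes the biaryl bond and the furan C–O bond together. The O-arylhydroxylamine A8 of ring C–D would condense with phloroglucinol A9, which would react as its keto tautomer. A [3,3] shift across the N–O bond would make the hindered C–C bond, and the liberated ring C phenol would displace the nitrogen to close the furan, giving A7.
- In its favour: one metal-free step replaces bromination, cross-coupling and C–H cyclisation (steps 10, 14, 15). The site on ring C is unambiguous because its other ortho position is blocked by the ring D ether. On the biaryl and furan construction it is better than the chosen plan in both step count and regiocontrol.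
- Against it: ring B arrives from A9 as a symmetrical unit. A7 lacks the oxygen on the carbon between its two hydroxyls, those two hydroxyls must be told apart, and the dioxin with ring A must be built last between two electron-rich partners. A8 needs an N–O bond-forming step on a hindered phenol.
- Comparison: the plans are complementary. Alternative 3 solves the furan and postpones the dioxin; the chosen plan solves the dioxin first with the quinone and accepts a longer furan sequence.

Key step: step 5

## Route

Step 1
Reactants: 1 methoxy-1,4-benzoquinone
Product: 2 2-chloro-5-methoxybenzene-1,4-diol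
Conditions: HCl (4 M in 1,4-dioxane), CHCl3, 0 °C to rt
Reagents that add atoms: hydrogen chloride, Cl
Why: Hydrochlorination of a quinone (conjugate addition of chloride, then enolisation to the hydroquinone); chloride should enter C5, β to the carbonyl that is not deactivated as a vinylogous ester of the methoxyl, as other nucleophiles do with this quinone.

Step 2
Reactants: 2 2-chloro-5-methoxybenzene-1,4-diol
Product: 3 2-chloro-5-methoxy-1,4-benzoquinone
Conditions: PhI(OAc)2, MeCN–H2O, 0 °C
Reagents that add atoms: none
Why: Two-electron oxidation of a hydroquinone to the quinone by PhI(OAc)2, a trivalent iodine reagent; the conditions are mild and non-nucleophilic, so the vinylic chloride and the methoxyl should survive.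

Step 3
Reactants: 3 2-chloro-5-methoxy-1,4-benzoquinone
Product: 4 2,3-dichloro-5-methoxybenzene-1,4-diol
Conditions: HCl (4 M in 1,4-dioxane), AcOH, rt
Reagents that add atoms: hydrogen chloride, Cl
Why: Second quinone hydrochlorination, of the kind that takes chloro-1,4-benzoquinones to the vicinal dichlorohydroquinones; C6 is the electron-rich α-carbon of the methoxy enone and should resist nucleophiles, so chloride should add at C3 next to the first chlorine, and aromatisation makes that addition irreversible.

Step 4
Reactants: 4 2,3-dichloro-5-methoxybenzene-1,4-diol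
Product: 5 2,3-dichloro-5-methoxy-1,4-benzoquinone
Conditions: PhI(OAc)2, MeCN–H2O, 0 °C
Reagents that add atoms: none
Why: Hydroquinone-to-quinone oxidation as in step 2; the product, a doubly vinylogous acid chloride, should be stable enough to isolate once water is removed.

Step 5
Reactants: 5 2,3-dichloro-5-methoxy-1,4-benzoquinone; 6 3,4-dihydroxy-5-methoxybenzaldehyde
Product: 9 2,9-dimethoxy-1,4-dioxo-1,4-dihydrodibenzo[b,e][1,4]dioxine-7-carbaldehyde, via disodium catecholate 7 (not isolated), via aryloxy chloroquinone phenoxide 8 (not isolated)
Conditions: 6, NaH (2.05 equiv), DMF, 0 °C; then slow addition to 5, DMF (0.02 M), −40 °C to rt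
Reagents that add atoms: none
Why: Both dioxin C–O bonds should arise by vinylic addition–elimination, in which a phenoxide adds in conjugate fashion to a quinone carbon that carries chlorine and the resulting enolate expels chloride; the closest known reaction is the annulation of catechols onto 2,3-dichloro-1,4-naphthoquinone or chloranil to give dioxin-fused quinones. The first substitution is intermolecular and gives 8; the second is a 6-endo-trig attack of the remaining phenoxide on the neighbouring C–Cl carbon, after which loss of chloride restores the quinone and closes the dioxin. No stereocentre is formed. The step needs one orientation of two unsymmetrical partners: in 7 the oxygen meta to the formyl group is the more nucleophilic (its charge is not delocalised into the aldehyde and it has one ortho substituent fewer), and in 5 C2 is the more electrophilic chlorinated carbon because it is β to the C4 carbonyl, whereas C3 is β to the C1 carbonyl that is deactivated as a vinylogous ester of the methoxyl. Pairing these two sites gives the connectivity of 9, with both methoxyls on the same edge of the tricycle. The dianion is preformed with NaH because a carbonate base would leave mainly the monoanion on the oxygen para to the formyl group, which would attack C2 first and reverse the orientation. Slow addition of 7 to 5 at low temperature and high dilution should suppress double intermolecular substitution and electron transfer, and chloride should be displaced in preference to the methoxyl because the C–Cl carbons are the better acceptors and chloride the better leaving group.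

Step 6
Reactants: 9 2,9-dimethoxy-1,4-dioxo-1,4-dihydrodibenzo[b,e][1,4]dioxine-7-carbaldehyde
Product: 10 1,4-dihydroxy-2,9-dimethoxydibenzo[b,e][1,4]dioxine-7-carbaldehyde
Conditions: Na2S2O4, THF–H2O, rt, Ar
Reagents that add atoms: none
Why: Dithionite reduction of a quinone to the hydroquinone; the aromatic aldehyde should not be reduced at room temperature.

Step 7
Reactants: 10 1,4-dihydroxy-2,9-dimethoxydibenzo[b,e][1,4]dioxine-7-carbaldehyde
Product: 11 1-hydroxy-2,9-dimethoxy-4-(propan-2-yloxy)dibenzo[b,e][1,4]dioxine-7-carbaldehyde
Conditions: 2-bromopropane (1.1 equiv), K2CO3 (1.1 equiv), DMF, 40 °C, Ar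
Reagents that add atoms: 2-bromopropane, CC(C)Br
Why: Williamson etherification; the C4 hydroxyl has a ring hydrogen as neighbour and two meta oxygens (less hindered, more acidic), whereas the C1 hydroxyl lies between the methoxyl and a dioxin oxygen, and a secondary halide amplifies this steric difference. The isopropyl ether is later removed together with the methyl ethers.

Step 8
Reactants: 11 1-hydroxy-2,9-dimethoxy-4-(propan-2-yloxy)dibenzo[b,e][1,4]dioxine-7-carbaldehyde; 12 1-bromo-3,5-dimethoxybenzene
Product: 13 1-(3,5-dimethoxyphenoxy)-2,9-dimethoxy-4-(propan-2-yloxy)dibenzo[b,e][1,4]dioxine-7-carbaldehyde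
Conditions: CuI (10 mol %), picolinic acid (20 mol %), K3PO4, DMSO, 90 °C, Ar
Reagents that add atoms: none
Why: Ullmann-type diaryl ether synthesis with monovalent copper and picolinic acid, a system suited to ortho,ortho-disubstituted phenols; the aldehyde is non-enolisable and the alkyl ethers are inert.

Step 9
Reactants: 13 1-(3,5-dimethoxyphenoxy)-2,9-dimethoxy-4-(propan-2-yloxy)dibenzo[b,e][1,4]dioxine-7-carbaldehyde
Product: 15 1-(3,5-dimethoxyphenoxy)-2,9-dimethoxy-4-(propan-2-yloxy)dibenzo[b,e][1,4]dioxin-7-ol, via aryl formate 14 (not isolated)
Conditions: mCPBA, CH2Cl2, 0 °C to rt; then K2CO3 (cat.), MeOH, rt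
Reagents that add atoms: 3-chloroperoxybenzoic acid, OOC(=O)c1cccc(Cl)c1
Why: Baeyer–Villiger oxidation of an electron-rich benzaldehyde (Dakin-type); aryl migration is favoured by the para oxygen and two meta oxygens, as in 3,4,5-trialkoxybenzaldehydes, and the formate is cleaved by methanolysis.

Step 10
Reactants: 15 1-(3,5-dimethoxyphenoxy)-2,9-dimethoxy-4-(propan-2-yloxy)dibenzo[b,e][1,4]dioxin-7-ol
Product: 16 6-bromo-1-(3,5-dimethoxyphenoxy)-2,9-dimethoxy-4-(propan-2-yloxy)dibenzo[b,e][1,4]dioxin-7-ol
Conditions: NBS (1.0 equiv), i-Pr2NH (10 mol %), CH2Cl2, −78 to −20 °C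
Reagents that add atoms: N-bromosuccinimide, BrN1C(=O)CCC1=O
Why: Amine-catalysed ortho-bromination of a phenol; the hydrogen-bonded phenol should react at low temperature where the aryl ethers of rings A and E are slow, and of the two ortho positions C6 is para to the C9 methoxyl and next to the tied-back dioxin oxygen, whereas C8 is shielded by the outward-pointing methyl of that methoxyl.

Step 11
Reactants: 17 5-bromo-2,4-dimethoxybenzaldehyde
Product: 19 5-bromo-2,4-dimethoxyphenol, via aryl formate 18 (not isolated)
Conditions: mCPBA, CH2Cl2, rt; then K2CO3 (cat.), MeOH, rt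
Reagents that add atoms: 3-chloroperoxybenzoic acid, OOC(=O)c1cccc(Cl)c1
Why: Baeyer–Villiger oxidation with aryl migration driven by ortho and para methoxyls, then methanolysis of the formate; the bromine that will become the biaryl carbon is already in place.

Step 12
Reactants: 19 5-bromo-2,4-dimethoxyphenol; 20 3,5-dimethoxyphenylboronic acid
Product: 21 1-bromo-5-(3,5-dimethoxyphenoxy)-2,4-dimethoxybenzene
Conditions: Cu(OAc)2 (20 mol %), pyridine, 4 Å molecular sieves, CH2Cl2, O2 (1 atm), rt
Reagents that add atoms: none
Why: Chan–Lam coupling of a phenol with an arylboronic acid under divalent copper and oxygen; it runs at room temperature and should leave the aryl bromide untouched, which a coupling with an aryl halide partner would not guarantee.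

Step 13
Reactants: 21 1-bromo-5-(3,5-dimethoxyphenoxy)-2,4-dimethoxybenzene
Product: 22 2-[5-(3,5-dimethoxyphenoxy)-2,4-dimethoxyphenyl]-4,4,5,5-tetramethyl-1,3,2-dioxaborolane
Conditions: B2pin2, Pd(dppf)Cl2 (3 mol %), KOAc, 1,4-dioxane, 90 °C
Reagents that add atoms: bis(pinacolato)diboron, CC1(C)OB(OC1(C)C)B1OC(C)(C)C(C)(C)O1
Why: Miyaura borylation of an aryl bromide; with a single ortho substituent the boronate should be stable to protodeboronation.

Step 14
Reactants: 16 6-bromo-1-(3,5-dimethoxyphenoxy)-2,9-dimethoxy-4-(propan-2-yloxy)dibenzo[b,e][1,4]dioxin-7-ol; 22 2-[5-(3,5-dimethoxyphenoxy)-2,4-dimethoxyphenyl]-4,4,5,5-tetramethyl-1,3,2-dioxaborolane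
Product: 23 6-[5-(3,5-dimethoxyphenoxy)-2,4-dimethoxyphenyl]-1-(3,5-dimethoxyphenoxy)-2,9-dimethoxy-4-(propan-2-yloxy)dibenzo[b,e][1,4]dioxin-7-ol
Conditions: Pd(OAc)2 (5 mol %), SPhos (10 mol %), K3PO4, toluene–H2O, 90 °C
Reagents that add atoms: none
Why: Suzuki–Miyaura coupling to a tri-ortho-substituted biaryl; a dialkylbiarylphosphine ligand is used because it accepts hindered, electron-rich bromides and free ortho phenols.

Step 15
Reactants: 23 6-[5-(3,5-dimethoxyphenoxy)-2,4-dimethoxyphenyl]-1-(3,5-dimethoxyphenoxy)-2,9-dimethoxy-4-(propan-2-yloxy)dibenzo[b,e][1,4]dioxin-7-ol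
Product: 24 octamethyl isopropyl ether of phlorofucofuroeckol A (isopropyl on the ring A oxygen para to the ring E ether, methyl on the other eight oxygens)
Conditions: Pd(OAc)2 (10 mol %), IPr (20 mol %), MesCO2Na, K2CO3, 4,5-diazafluoren-9-one, mesitylene, air, 120 °C
Reagents that add atoms: none
Why: Phenol-directed C–H activation and C–O cyclisation of a 2-arylphenol to a dibenzofuran; the palladium phenoxide (divalent palladium) metalates the only ortho hydrogen of ring C through a six-membered palladacycle, and C–O reductive elimination closes the furan, with air as terminal oxidant. Because the other ortho position of ring C bears a methoxyl, the furan oxygen can only be placed on the carbon next to the ring D ether.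

Step 16
Reactants: 24 octamethyl isopropyl ether of phlorofucofuroeckol A
Product: 25 phlorofucofuroeckol A
Conditions: BBr3 (excess), CH2Cl2, −78 °C to rt; then H2O, 0 °C, Ar
Reagents that add atoms: none
Why: Lewis-acid dealkylation of aryl alkyl ethers; bromide attacks the methyl and isopropyl carbons, while the diaryl ether, dioxin and furan bonds have no carbon open to substitution and should survive if the mixture is kept cold and quenched without heating.

## Compound list

1 | methoxy-1,4-benzoquinone | COC1=CC(=O)C=CC1=O | starting material
2 | 2-chloro-5-methoxybenzene-1,4-diol | COc1cc(O)c(Cl)cc1O | intermediate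
3 | 2-chloro-5-methoxy-1,4-benzoquinone | COC1=CC(=O)C(Cl)=CC1=O | intermediate
4 | 2,3-dichloro-5-methoxybenzene-1,4-diol | COc1cc(O)c(Cl)c(Cl)c1O | intermediate
5 | 2,3-dichloro-5-methoxy-1,4-benzoquinone | COC1=CC(=O)C(Cl)=C(Cl)C1=O | intermediate
6 | 3,4-dihydroxy-5-methoxybenzaldehyde | O=Cc1cc(O)c(O)c(OC)c1 | starting material
7 | disodium 5-formyl-3-methoxybenzene-1,2-diolate | [Na+].[Na+].[O-]c1cc(C=O)cc(OC)c1[O-] | intermediate
8 | sodium 2-[(2-chloro-4-methoxy-3,6-dioxocyclohexa-1,4-dien-1-yl)oxy]-4-formyl-6-methoxyphenolate | COC1=CC(=O)C(Oc2cc(C=O)cc(OC)c2[O-])=C(Cl)C1=O.[Na+] | intermediate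
9 | 2,9-dimethoxy-1,4-dioxo-1,4-dihydrodibenzo[b,e][1,4]dioxine-7-carbaldehyde | COC1=CC(=O)C2=C(Oc3c(OC)cc(C=O)cc3O2)C1=O | intermediate
10 | 1,4-dihydroxy-2,9-dimethoxydibenzo[b,e][1,4]dioxine-7-carbaldehyde | COc1cc(O)c2Oc3cc(C=O)cc(OC)c3Oc2c1O | intermediate
11 | 1-hydroxy-2,9-dimethoxy-4-(propan-2-yloxy)dibenzo[b,e][1,4]dioxine-7-carbaldehyde | COc1cc(OC(C)C)c2Oc3cc(C=O)cc(OC)c3Oc2c1O | intermediate
12 | 1-bromo-3,5-dimethoxybenzene | COc1cc(Br)cc(OC)c1 | starting material
13 | 1-(3,5-dimethoxyphenoxy)-2,9-dimethoxy-4-(propan-2-yloxy)dibenzo[b,e][1,4]dioxine-7-carbaldehyde | COc1cc(OC(C)C)c2Oc3cc(C=O)cc(OC)c3Oc2c1Oc1cc(OC)cc(OC)c1 | intermediate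
14 | 1-(3,5-dimethoxyphenoxy)-2,9-dimethoxy-4-(propan-2-yloxy)dibenzo[b,e][1,4]dioxin-7-yl formate | COc1cc(OC(C)C)c2Oc3cc(OC=O)cc(OC)c3Oc2c1Oc1cc(OC)cc(OC)c1 | intermediate
15 | 1-(3,5-dimethoxyphenoxy)-2,9-dimethoxy-4-(propan-2-yloxy)dibenzo[b,e][1,4]dioxin-7-ol | COc1cc(OC(C)C)c2Oc3cc(O)cc(OC)c3Oc2c1Oc1cc(OC)cc(OC)c1 | intermediate
16 | 6-bromo-1-(3,5-dimethoxyphenoxy)-2,9-dimethoxy-4-(propan-2-yloxy)dibenzo[b,e][1,4]dioxin-7-ol | COc1cc(OC(C)C)c2Oc3c(Br)c(O)cc(OC)c3Oc2c1Oc1cc(OC)cc(OC)c1 | intermediate
17 | 5-bromo-2,4-dimethoxybenzaldehyde | COc1cc(OC)c(C=O)cc1Br | starting material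
18 | 5-bromo-2,4-dimethoxyphenyl formate | COc1cc(OC)c(OC=O)cc1Br | intermediate
19 | 5-bromo-2,4-dimethoxyphenol | COc1cc(OC)c(O)cc1Br | intermediate
20 | 3,5-dimethoxyphenylboronic acid | COc1cc(OC)cc(c1)B(O)O | starting material
21 | 1-bromo-5-(3,5-dimethoxyphenoxy)-2,4-dimethoxybenzene | COc1cc(OC)c(Oc2cc(OC)cc(OC)c2)cc1Br | intermediate
22 | 2-[5-(3,5-dimethoxyphenoxy)-2,4-dimethoxyphenyl]-4,4,5,5-tetramethyl-1,3,2-dioxaborolane | COc1cc(OC)c(Oc2cc(OC)cc(OC)c2)cc1B1OC(C)(C)C(C)(C)O1 | intermediate
23 | 6-[5-(3,5-dimethoxyphenoxy)-2,4-dimethoxyphenyl]-1-(3,5-dimethoxyphenoxy)-2,9-dimethoxy-4-(propan-2-yloxy)dibenzo[b,e][1,4]dioxin-7-ol | COc1cc(OC(C)C)c2Oc3c(-c4cc(Oc5cc(OC)cc(OC)c5)c(OC)cc4OC)c(O)cc(OC)c3Oc2c1Oc1cc(OC)cc(OC)c1 | intermediate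
24 | octamethyl isopropyl ether of phlorofucofuroeckol A | COc1cc(OC)cc(Oc2c(OC)cc(OC(C)C)c3c2Oc2c(OC)cc4oc5c(Oc6cc(OC)cc(OC)c6)c(OC)cc(OC)c5c4c2O3)c1 | intermediate
25 | phlorofucofuroeckol A | Oc1cc(O)cc(Oc2c(O)cc(O)c3c2Oc2c(O)cc4oc5c(Oc6cc(O)cc(O)c6)c(O)cc(O)c5c4c2O3)c1 | target

## Step count and least certain steps

Total: 16 steps. Longest linear sequence: 13 steps (steps 1–10 and 14–16); the ring C–D branch (steps 11–13) joins at step 14.

**Step 5 (key step).** The catechol may attach in the reversed orientation, either because the phenoxide para to the formyl group reacts first or because the first attack goes to C3 of 5. The electron-rich dianion may also transfer an electron to the quinone, or the second substitution may occur between molecules. The orientation rests on two electronic preferences that are each plausible but not large.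
Fallback (from 6, back at 9): the more acidic hydroxyl para to the formyl group would be protected (chloromethyl methyl ether, i-Pr2NEt, CH2Cl2, 0 °C) to give 3-hydroxy-5-methoxy-4-(methoxymethoxy)benzaldehyde F1. Its single phenoxide (K2CO3, MeCN, 0 °C) would displace one chloride of 5 to give 3-[(2-chloro-4-methoxy-3,6-dioxocyclohexa-1,4-dien-1-yl)oxy]-5-methoxy-4-(methoxymethoxy)benzaldehyde F2, so that only the site preference of the quinone remains to be relied on. CF3CO2H in CH2Cl2 would remove the acetal to give 3-[(2-chloro-4-methoxy-3,6-dioxocyclohexa-1,4-dien-1-yl)oxy]-4-hydroxy-5-methoxybenzaldehyde F3, and K2CO3 in DMF would close the dioxin to 9.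

**Step 10.** Bromination may occur at C8 instead of C6, since both are ortho to the hydroxyl and the electronic difference is small. It may also occur on the phloroglucinol-type ring E or at the free position of ring A, which are nearly as nucleophilic as the phenol ring.
Fallback (from 6, back at 16): the halogen would be placed before the competing rings exist. Bromination of 6 (Br2, NaOAc, AcOH), ortho to the 3-hydroxyl and para to the methoxyl as with isovanillin, would give 2-bromo-3,4-dihydroxy-5-methoxybenzaldehyde F8. Its dianion and 5 under the conditions of step 5 would give 6-bromo-2,9-dimethoxy-1,4-dioxo-1,4-dihydrodibenzo[b,e][1,4]dioxine-7-carbaldehyde F9; the ortho bromine lowers the nucleophilicity of the neighbouring oxide, so the stepwise variant described for step 5 may be needed here. Na2S2O4 would then give 6-bromo-1,4-dihydroxy-2,9-dimethoxydibenzo[b,e][1,4]dioxine-7-carbaldehyde F10, and 2-bromopropane with K2CO3 would give 6-bromo-1-hydroxy-2,9-dimethoxy-4-(propan-2-yloxy)dibenzo[b,e][1,4]dioxine-7-carbaldehyde F11. Oxidative coupling with 20 (Cu(OAc)2, pyridine, O2, rt), which spares the aryl bromide, would give 6-bromo-1-(3,5-dimethoxyphenoxy)-2,9-dimethoxy-4-(propan-2-yloxy)dibenzo[b,e][1,4]dioxine-7-carbaldehyde F12. mCPBA would give 6-bromo-1-(3,5-dimethoxyphenoxy)-2,9-dimethoxy-4-(propan-2-yloxy)dibenzo[b,e][1,4]dioxin-7-yl formate F13, and methanolysis would give 16.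

**Step 15.** The electron-rich phenol and polyether may be oxidised in air at 120 °C, and metalation of the ring C hydrogen next to the bulky ring D ether may be slow.
Fallback (from 16, back at 24): the furan would be closed by nucleophilic aromatic substitution of fluoride. Commercial 1-fluoro-3,5-dimethoxybenzene would be lithiated between fluorine and methoxyl (n-BuLi, THF, −78 °C), borylated and oxidised (B(OMe)3; H2O2, NaOH) to give 2-fluoro-4,6-dimethoxyphenol F14. Coupling with 12 (CuI, picolinic acid, K3PO4, DMSO) would give 2-(3,5-dimethoxyphenoxy)-1-fluoro-3,5-dimethoxybenzene F15. A second lithiation at the hydrogen flanked by fluorine and methoxyl, expected to be the most acidic ring position, and trapping with i-PrOBpin would give 2-[3-(3,5-dimethoxyphenoxy)-2-fluoro-4,6-dimethoxyphenyl]-4,4,5,5-tetramethyl-1,3,2-dioxaborolane F16. Suzuki–Miyaura coupling with 16 would give 6-[3-(3,5-dimethoxyphenoxy)-2-fluoro-4,6-dimethoxyphenyl]-1-(3,5-dimethoxyphenoxy)-2,9-dimethoxy-4-(propan-2-yloxy)dibenzo[b,e][1,4]dioxin-7-ol F17. Cs2CO3 in NMP at 140 °C would then displace fluoride with the phenoxide to give 24.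

**Step 7.** Both hydroxyls or the hindered one may be alkylated, because the rate difference between the two phenoxides is moderate. The hydroquinone may also be reoxidised by traces of air.
Fallback (from 10, back at 11): discrimination would be moved to an acyl transfer, which is more sensitive to double ortho substitution. Ac2O and pyridine would give 7-formyl-2,9-dimethoxydibenzo[b,e][1,4]dioxine-1,4-diyl diacetate F4. Controlled methanolysis (K2CO3 cat., MeOH, −20 °C) would remove the exposed C4 acetate to give 7-formyl-4-hydroxy-2,9-dimethoxydibenzo[b,e][1,4]dioxin-1-yl acetate F5. Mitsunobu etherification with propan-2-ol (PPh3, DIAD, THF) would give 7-formyl-2,9-dimethoxy-4-(propan-2-yloxy)dibenzo[b,e][1,4]dioxin-1-yl acetate F6, and methanolysis of the remaining acetate would give 11.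

**Step 8.** Coupling at the doubly ortho-substituted phenoxide may be slow, leaving time for reduction of the aryl bromide and for oxidative degradation of the electron-rich phenoxide at 90 °C.
Fallback (from 11, back at 13): a metal-free aryl transfer from trivalent iodine. (3,5-Dimethoxyphenyl)(2,4,6-trimethoxyphenyl)iodonium tosylate F7 would be made in one pot from 1-iodo-3,5-dimethoxybenzene, mCPBA, TsOH and 1,3,5-trimethoxybenzene. With t-BuOK in THF at room temperature it would transfer the less electron-rich aryl group to the phenoxide of 11 by ligand coupling to give 13.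

## Further compounds

F1 | step 5 | 3-hydroxy-5-methoxy-4-(methoxymethoxy)benzaldehyde | COCOc1c(O)cc(C=O)cc1OC
F2 | step 5 | 3-[(2-chloro-4-methoxy-3,6-dioxocyclohexa-1,4-dien-1-yl)oxy]-5-methoxy-4-(methoxymethoxy)benzaldehyde | COC1=CC(=O)C(Oc2cc(C=O)cc(OC)c2OCOC)=C(Cl)C1=O
F3 | step 5 | 3-[(2-chloro-4-methoxy-3,6-dioxocyclohexa-1,4-dien-1-yl)oxy]-4-hydroxy-5-methoxybenzaldehyde | COC1=CC(=O)C(Oc2cc(C=O)cc(OC)c2O)=C(Cl)C1=O
F4 | step 7 | 7-formyl-2,9-dimethoxydibenzo[b,e][1,4]dioxine-1,4-diyl diacetate | COc1cc(OC(C)=O)c2Oc3cc(C=O)cc(OC)c3Oc2c1OC(C)=O
F5 | step 7 | 7-formyl-4-hydroxy-2,9-dimethoxydibenzo[b,e][1,4]dioxin-1-yl acetate | COc1cc(O)c2Oc3cc(C=O)cc(OC)c3Oc2c1OC(C)=O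
F6 | step 7 | 7-formyl-2,9-dimethoxy-4-(propan-2-yloxy)dibenzo[b,e][1,4]dioxin-1-yl acetate | COc1cc(OC(C)C)c2Oc3cc(C=O)cc(OC)c3Oc2c1OC(C)=O
F7 | step 8 | (3,5-dimethoxyphenyl)(2,4,6-trimethoxyphenyl)iodonium tosylate | COc1cc(OC)cc([I+]c2c(OC)cc(OC)cc2OC)c1.Cc1ccc(cc1)S(=O)(=O)[O-]
F8 | step 10 | 2-bromo-3,4-dihydroxy-5-methoxybenzaldehyde | O=Cc1c(Br)c(O)c(O)c(OC)c1
F9 | step 10 | 6-bromo-2,9-dimethoxy-1,4-dioxo-1,4-dihydrodibenzo[b,e][1,4]dioxine-7-carbaldehyde | COC1=CC(=O)C2=C(Oc3c(OC)cc(C=O)c(Br)c3O2)C1=O
F10 | step 10 | 6-bromo-1,4-dihydroxy-2,9-dimethoxydibenzo[b,e][1,4]dioxine-7-carbaldehyde | COc1cc(O)c2Oc3c(Br)c(C=O)cc(OC)c3Oc2c1O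
F11 | step 10 | 6-bromo-1-hydroxy-2,9-dimethoxy-4-(propan-2-yloxy)dibenzo[b,e][1,4]dioxine-7-carbaldehyde | COc1cc(OC(C)C)c2Oc3c(Br)c(C=O)cc(OC)c3Oc2c1O
F12 | step 10 | 6-bromo-1-(3,5-dimethoxyphenoxy)-2,9-dimethoxy-4-(propan-2-yloxy)dibenzo[b,e][1,4]dioxine-7-carbaldehyde | COc1cc(OC(C)C)c2Oc3c(Br)c(C=O)cc(OC)c3Oc2c1Oc1cc(OC)cc(OC)c1
F13 | step 10 | 6-bromo-1-(3,5-dimethoxyphenoxy)-2,9-dimethoxy-4-(propan-2-yloxy)dibenzo[b,e][1,4]dioxin-7-yl formate | COc1cc(OC(C)C)c2Oc3c(Br)c(OC=O)cc(OC)c3Oc2c1Oc1cc(OC)cc(OC)c1
F14 | step 15 | 2-fluoro-4,6-dimethoxyphenol | COc1cc(OC)c(O)c(F)c1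
F15 | step 15 | 2-(3,5-dimethoxyphenoxy)-1-fluoro-3,5-dimethoxybenzene | COc1cc(OC)c(Oc2cc(OC)cc(OC)c2)c(F)c1
F16 | step 15 | 2-[3-(3,5-dimethoxyphenoxy)-2-fluoro-4,6-dimethoxyphenyl]-4,4,5,5-tetramethyl-1,3,2-dioxaborolane | COc1cc(OC)c(B2OC(C)(C)C(C)(C)O2)c(F)c1Oc1cc(OC)cc(OC)c1
F17 | step 15 | 6-[3-(3,5-dimethoxyphenoxy)-2-fluoro-4,6-dimethoxyphenyl]-1-(3,5-dimethoxyphenoxy)-2,9-dimethoxy-4-(propan-2-yloxy)dibenzo[b,e][1,4]dioxin-7-ol | COc1cc(OC(C)C)c2Oc3c(-c4c(F)c(Oc5cc(OC)cc(OC)c5)c(OC)cc4OC)c(O)cc(OC)c3Oc2c1Oc1cc(OC)cc(OC)c1
A1 | alternative 1 | target skeleton as pentamethyl diethyl ether with one free phenol on each of rings D and E | CCOc1cc(O)cc(Oc2c(OC)cc(OC)c3c2Oc2c(OC)cc4oc5c(Oc6cc(O)cc(OCC)c6)c(OC)cc(OC)c5c4c2O3)c1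
A2 | alternative 1 | A–B–C core pentamethyl ether carrying two ethynyloxy groups in place of rings D and E | C#COc1c(OC)cc(OC)c2c1Oc1c(OC)cc3oc4c(OC#C)c(OC)cc(OC)c4c3c1O2
A3 | alternative 1 | 3-ethoxycyclobut-2-en-1-one | CCOC1=CC(=O)C1
A4 | alternative 2 | 2-(3,5-dimethoxyphenoxy)-5-ethoxy-3-(propan-2-yloxy)-4-(triethylsilyloxy)phenol | Oc1cc(OCC)c(O[Si](CC)(CC)CC)c(OC(C)C)c1Oc1cc(OC)cc(OC)c1
A5 | alternative 2 | racemic 2-(3,5-dimethoxyphenoxy)-4-(1-ethoxyethenyl)-3-(propan-2-yloxy)-4-(triethylsilyloxy)cyclobut-2-en-1-one | C=C(OCC)C1(O[Si](CC)(CC)CC)C(OC(C)C)=C(Oc2cc(OC)cc(OC)c2)C1=O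
A6 | alternative 2 | 3-(3,5-dimethoxyphenoxy)-4-(propan-2-yloxy)cyclobut-3-ene-1,2-dione | CC(C)OC1=C(Oc2cc(OC)cc(OC)c2)C(=O)C1=O
A7 | alternative 3 | 6-(3,5-dimethoxyphenoxy)-7,9-dimethoxydibenzo[b,d]furan-1,3-diol | COc1cc(OC)cc(Oc2c(OC)cc(OC)c3c2oc2cc(O)cc(O)c23)c1
A8 | alternative 3 | O-[2-(3,5-dimethoxyphenoxy)-3,5-dimethoxyphenyl]hydroxylamine | NOc1cc(OC)cc(OC)c1Oc1cc(OC)cc(OC)c1
A9 | alternative 3 | phloroglucinol (benzene-1,3,5-triol) | Oc1cc(O)cc(O)c1
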